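**Plan**

- Retrosynthesis cuts: the two acetates; C14–C15 and C13–CH3 (alkyne carboalumination, then formaldehyde); C9–C11 together with a 1,3-shift of oxygen from C9 to C7; C3–C4 (ring A); C10–C1 and C10–CH3. What remains is (S)-carvone as ring B.
- Forward: ring B is carvone. Two α'-alkylations build quaternary C10 (methyl, then a 2-sulfonylallyl arm that is C1–C3). Ring A closes last by a hydrogen-atom-transfer radical cyclization from C4 to C3, which also creates the gem-dimethyl carbon. Then the side chain is added at C9, the enone is transposed, C7 is reduced, the sulfone is removed, the alkyne is carboaluminated and the diol is acetylated.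
- Enabling feature: C4 carries two methyls and is bonded to ring-fusion carbon C5 of ring B, and the C7–O / C8–CH3 / C8=C9 array of ring B is the carvone enone after transposition. The isopropenyl group of carvone on C5 is therefore a latent tertiary C4 radical.
- Stereochemistry: C5 comes from (S)-carvone; C10 is set by alkylation anti to the isopropenyl group, which fixes the trans ring fusion; C7 by axial hydride delivery; the E-C13=C14 bond by syn-carboalumination.
- The phenylsulfonyl group on C2 is a temporary activating group that enforces 6-endo closure; it is removed reductively in step 9.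

Key step: step 5

Remark: labdane numbering (C1–C10 decalin, C11–C16 side chain) is used for the bicyclic compounds and for the carbons of their precursors; centres that are erased later (the methyl-bearing carbon of 6, C2 of 9 and 12–14, C9 of 12) are left undefined in the SMILES.

Step 1
Reactants: 1 phenyl vinyl sulfone
Product: 2 2-(phenylsulfonyl)prop-2-en-1-ol
Conditions: HCHO (37% aq.), DABCO, THF, rt
Reagents that add atoms: formaldehyde, C=O
Why: Morita–Baylis–Hillman reaction, in which DABCO adds reversibly to the vinyl sulfone and the α-sulfonyl carbanion is trapped by formaldehyde, the aldehyde best suited to this sluggish acceptor class; no stereocentre is formed.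

Step 2
Reactants: 2 2-(phenylsulfonyl)prop-2-en-1-ol
Product: 3 3-bromo-2-(phenylsulfonyl)prop-1-ene
Conditions: PBr3, Et2O, 0 °C
Reagents that add atoms: phosphorus tribromide, BrP(Br)Br
Why: PBr3 should convert the primary allylic alcohol into the bromide through its phosphite ester (direct or allylic displacement give the same product), as with the analogous acrylate-derived alcohols.

Step 3
Reactants: 4 (S)-(+)-carvone
Product: 6 (5S)-2,6-dimethyl-5-(prop-1-en-2-yl)cyclohex-2-en-1-one (6-methylcarvone; epimers at the new methyl carbon), via lithium dienolate of carvone 5 (not isolated)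
Conditions: LiN(iPr)2, THF, −78 °C; MeI, −78 → 0 °C
Reagents that add atoms: iodomethane, CI
Why: Kinetic deprotonation at the α' carbon (the future C10) gives the cross-conjugated dienolate, which is C-methylated (enolate alkylation); the epimer mixture is of no consequence because this centre is enolized again in step 4.

Step 4
Reactants: 6 6-methylcarvone; 3 3-bromo-2-(phenylsulfonyl)prop-1-ene
Product: 8 (5R,6R)-2,6-dimethyl-6-[2-(phenylsulfonyl)prop-2-en-1-yl]-5-(prop-1-en-2-yl)cyclohex-2-en-1-one (sulfonylallyl arm trans and methyl cis to the isopropenyl group), via lithium dienolate of 6-methylcarvone 7 (not isolated)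
Conditions: LiN(iPr)2, THF, −78 °C; enolate added to 3 (slight excess), −78 → −30 °C
Reagents that add atoms: none
Why: Enolate alkylation by addition–elimination on the 2-sulfonylallyl bromide; the neighbouring isopropenyl group should sit pseudoaxial to avoid allylic strain with the enolate methyl, so the electrophile should enter anti to it and set the quaternary carbon (future C10) with the new arm trans to the isopropenyl group.

Step 5
Reactants: 8 (5R,6R)-6-methyl-6-(2-sulfonylallyl)carvone
Product: 9 (4aR,8aR)-2,5,5,8a-tetramethyl-7-(phenylsulfonyl)-4a,5,6,7,8,8a-hexahydronaphthalen-1(4H)-one (trans-fused; C9 ketone with C7=C8; sulfone on C2 as epimers)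
Conditions: Fe(acac)3 (30 mol%), PhSiH3, EtOH/(CH2OH)2, 60 °C, high dilution
Reagents that add atoms: none
Why: The iron hydride formed from Fe(acac)3 and PhSiH3 should transfer a hydrogen atom to the CH2 terminus of the electron-rich isopropenyl group, which makes that carbon the second methyl on C4 and leaves a tertiary radical at C4; this radical adds to the unsubstituted terminus (C3) of the vinyl sulfone, and the α-sulfonyl radical is then reduced and protonated. The closest known reaction type is the hydrogen-atom-transfer-initiated reductive olefin coupling (radical Giese addition) in its intramolecular form. Ring A closes in the 6-endo-trig mode, because attack at C3 is the conjugate position and gives the sulfone-stabilized radical, whereas 5-exo attack at C2 would be contra-polar and would hit the substituted carbon. No stereocentre of the target is created: C5 and C10 are already fixed with the two reacting arms trans-diequatorial on ring B, so only the trans-decalin can form, and the new C2 centre disappears with the sulfone in step 9. The step needs hydrogen-atom transfer to the 1,1-dialkyl alkene in preference to the enone and the vinyl sulfone, which their electron-poor character should secure, and cyclization faster than reduction of the tertiary radical, which the chair-like pre-organization and dilution should secure.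

Step 6
Reactants: 9 bicyclic sulfonyl enone; 10 (4-bromobut-1-yn-1-yl)trimethylsilane
Product: 12 (4aR,8aR)-2,5,5,8a-tetramethyl-7-(phenylsulfonyl)-1-[4-(trimethylsilyl)but-3-yn-1-yl]-1,4,4a,5,6,7,8,8a-octahydronaphthalen-1-ol (tertiary allylic alcohol at C9), via 4-(trimethylsilyl)but-3-ynylmagnesium bromide 11 (not isolated)
Conditions: Mg, THF, rt (from 10); then 9, LaCl3·2LiCl, THF, 0 °C
Reagents that add atoms: none
Why: Grignard 1,2-addition to the enone carbonyl (C9), promoted by LaCl3·2LiCl to suppress enolization and conjugate addition at this hindered ketone; the configuration of the new carbinol centre is irrelevant because it becomes sp2 in step 7.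

Step 7
Reactants: 12 tertiary allylic alcohol
Product: 13 (4aR,8aR)-3,4a,8,8-tetramethyl-6-(phenylsulfonyl)-4-[4-(trimethylsilyl)but-3-yn-1-yl]-4a,5,6,7,8,8a-hexahydronaphthalen-2(1H)-one (8-en-7-one with the side chain on C9)
Conditions: [C5H5NH][CrO3Cl] (pyridinium chlorochromate), 4 Å molecular sieves, CH2Cl2, rt
Reagents that add atoms: pyridinium chlorochromate (source of the C7 oxygen), [O-][Cr](=O)(=O)Cl.c1cc[nH+]cc1
Why: Dauben–Babler oxidative 1,3-transposition, in which the tertiary allylic chromate ester undergoes a [3,3] shift to C7 and is oxidized there, so that the double bond moves to C8=C9 (tetrasubstituted, bearing the side chain) and the carbonyl appears at C7.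

Step 8
Reactants: 13 8-en-7-one
Product: 14 (2R,4aR,8aR)-3,4a,8,8-tetramethyl-6-(phenylsulfonyl)-4-[4-(trimethylsilyl)but-3-yn-1-yl]-1,2,4a,5,6,7,8,8a-octahydronaphthalen-2-ol (C7 alcohol cis to the C10 methyl)
Conditions: NaBH4, CeCl3·7H2O, MeOH, −78 → 0 °C
Reagents that add atoms: none
Why: Luche 1,2-reduction, in which hydride should add axially from the face of the axial C5–H (opposite to the axial C10 methyl) to give the pseudoequatorial C7 alcohol, as in the reduction of carvone to cis-carveol.

Step 9
Reactants: 14 sulfonyl allylic alcohol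
Product: 15 (2R,4aR,8aR)-4-(but-3-yn-1-yl)-3,4a,8,8-tetramethyl-1,2,4a,5,6,7,8,8a-octahydronaphthalen-2-ol
Conditions: Na/Hg (6%), MeOH, −20 °C → rt; then K2CO3, rt
Reagents that add atoms: none
Why: Reductive desulfonylation by electron transfer from sodium amalgam cleaves the C2–S bond and methanol protonates the carbanion, which removes the activating group, and base-mediated methanolysis then cleaves the alkynyl–silicon bond; no stereocentre is touched.

Step 10
Reactants: 15 terminal alkyne
Product: 18 (5R,7R,10R)-labda-8,13E-diene-7,15-diol, via alkenyldimethylalane 16 (not isolated), via lithium alkenylaluminate 17 (not isolated)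
Conditions: Me3Al, Cp2ZrCl2 (25 mol%), CH2Cl2, 0 °C → rt; volatiles removed; n-BuLi, THF, −78 °C; (CH2O)n, rt
Reagents that add atoms: trimethylaluminium, C[Al](C)C; formaldehyde (from paraformaldehyde), C=O
Why: Zirconium-catalysed carboalumination adds methyl and aluminium syn across the terminal alkyne (methyl to the internal carbon), and hydroxymethylation of the derived aluminate with formaldehyde proceeds with retention, which should set the E-trisubstituted C13=C14 bond; the C7 hydroxyl is carried as its aluminium alkoxide.

Step 11
Reactants: 18 diol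
Product: 19 (5R,7R,10R)-labda-8,13E-diene-7,15-diyl diacetate (target)
Conditions: Ac2O, pyridine, DMAP (cat.), CH2Cl2, rt
Reagents that add atoms: acetic anhydride, CC(=O)OC(C)=O
Why: DMAP-catalysed acylation of the primary allylic and the secondary allylic alcohol should give the diacetate without affecting any stereocentre.

**Compound list**

1 | phenyl vinyl sulfone | C=CS(=O)(=O)c1ccccc1 | starting material
2 | 2-(phenylsulfonyl)prop-2-en-1-ol | OCC(=C)S(=O)(=O)c1ccccc1 | intermediate
3 | 3-bromo-2-(phenylsulfonyl)prop-1-ene | BrCC(=C)S(=O)(=O)c1ccccc1 | intermediate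
4 | (S)-(+)-carvone | CC1=CC[C@@H](CC1=O)C(C)=C | starting material
5 | lithium dienolate of carvone | CC1=CC[C@@H](C=C1O[Li])C(C)=C | intermediate
6 | (5S)-2,6-dimethyl-5-(prop-1-en-2-yl)cyclohex-2-en-1-one (6-methylcarvone, epimers at the methyl carbon) | CC1=CC[C@@H](C(C)C1=O)C(C)=C | intermediate
7 | lithium dienolate of 6-methylcarvone | CC1=CC[C@@H](C(C)=C1O[Li])C(C)=C | intermediate
8 | (5R,6R)-2,6-dimethyl-6-[2-(phenylsulfonyl)prop-2-en-1-yl]-5-(prop-1-en-2-yl)cyclohex-2-en-1-one | O=C1C(C)=CC[C@H](C(C)=C)[C@@]1(C)CC(=C)S(=O)(=O)c1ccccc1 | intermediate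
9 | (4aR,8aR)-2,5,5,8a-tetramethyl-7-(phenylsulfonyl)-4a,5,6,7,8,8a-hexahydronaphthalen-1(4H)-one (trans-fused, sulfonyl epimers) | O=C1C(C)=CC[C@@H]2C(C)(C)CC(S(=O)(=O)c3ccccc3)C[C@@]12C | intermediate
10 | (4-bromobut-1-yn-1-yl)trimethylsilane | C[Si](C)(C)C#CCCBr | starting material
11 | 4-(trimethylsilyl)but-3-ynylmagnesium bromide | C[Si](C)(C)C#CCC[Mg]Br | intermediate
12 | (4aR,8aR)-2,5,5,8a-tetramethyl-7-(phenylsulfonyl)-1-[4-(trimethylsilyl)but-3-yn-1-yl]-1,4,4a,5,6,7,8,8a-octahydronaphthalen-1-ol | OC1(CCC#C[Si](C)(C)C)C(C)=CC[C@@H]2C(C)(C)CC(S(=O)(=O)c3ccccc3)C[C@@]12C | intermediate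
13 | (4aR,8aR)-3,4a,8,8-tetramethyl-6-(phenylsulfonyl)-4-[4-(trimethylsilyl)but-3-yn-1-yl]-4a,5,6,7,8,8a-hexahydronaphthalen-2(1H)-one | C[Si](C)(C)C#CCCC1=C(C)C(=O)C[C@@H]2C(C)(C)CC(S(=O)(=O)c3ccccc3)C[C@@]12C | intermediate
14 | (2R,4aR,8aR)-3,4a,8,8-tetramethyl-6-(phenylsulfonyl)-4-[4-(trimethylsilyl)but-3-yn-1-yl]-1,2,4a,5,6,7,8,8a-octahydronaphthalen-2-ol | C[Si](C)(C)C#CCCC1=C(C)[C@H](O)C[C@@H]2C(C)(C)CC(S(=O)(=O)c3ccccc3)C[C@@]12C | intermediate
15 | (2R,4aR,8aR)-4-(but-3-yn-1-yl)-3,4a,8,8-tetramethyl-1,2,4a,5,6,7,8,8a-octahydronaphthalen-2-ol | C#CCCC1=C(C)[C@H](O)C[C@@H]2C(C)(C)CCC[C@@]12C | intermediate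
16 | alkenyldimethylalane (E; C7 oxygen as dimethylaluminium alkoxide) | C[Al](C)/C=C(\C)CCC1=C(C)[C@H](O[Al](C)C)C[C@@H]2C(C)(C)CCC[C@@]12C | intermediate
17 | lithium alkenyl(butyl)dimethylaluminate | [Li+].CCCC[Al-](C)(C)/C=C(\C)CCC1=C(C)[C@H](O[Al](C)C)C[C@@H]2C(C)(C)CCC[C@@]12C | intermediate
18 | (5R,7R,10R)-labda-8,13E-diene-7,15-diol | OC/C=C(\C)CCC1=C(C)[C@H](O)C[C@@H]2C(C)(C)CCC[C@@]12C | intermediate
19 | (5R,7R,10R)-labda-8,13E-diene-7,15-diyl diacetate | CC(=O)OC/C=C(\C)CCC1=C(C)[C@H](OC(C)=O)C[C@@H]2C(C)(C)CCC[C@@]12C | target

**Step count and risks**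

Total: 11 steps. Longest linear sequence: 10 steps (steps 1, 2 and 4–11, from phenyl vinyl sulfone through alkylating agent 3). The branch from (S)-carvone runs over 9 steps (steps 3–11) and joins at step 4.

Steps most likely to fail:

1. Step 5 (key step). The tertiary radical may be reduced before it cyclizes (net hydrogenation of the isopropenyl group), or the iron hydride may engage one of the electron-poor alkenes. The fallback generates the same radical without a metal hydride. It sets out from 8 and returns at 9. Markovnikov hydrobromination of the isopropenyl group of 8 (HBr in AcOH, 0 °C, as for carvone itself) should give the tertiary bromide F1. Slow addition of Bu3SnH with AIBN in benzene at 80 °C then abstracts bromine, and the C4 radical closes ring A by the same 6-endo Giese cyclization to give 9.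

2. Step 4. Unreacted enolate may add in a conjugate sense to the vinyl sulfone of the product, and the bulky acceptor may erode the facial selectivity at the new quaternary carbon. The fallback builds the quaternary centre before any acceptor is present. It sets out from 6 and returns at 8. The dienolate 7 is alkylated with 2,3-dibromoprop-1-ene to give the 2-bromoallyl ketone F2. Coupling of the vinyl bromide with PhSO2Na (CuI, L-proline sodium salt, DMSO, 95 °C) then installs the sulfone and gives 8.

3. Step 6. The basic organometallic may deprotonate instead of adding at the hindered C9 carbonyl (enolization, or proton abstraction next to the sulfone). The fallback replaces carbonyl addition and oxidative transposition by cross-coupling and allylic oxidation. It sets out from 9 and returns at 13. Conjugate reduction of 9 with Li[HB(sBu)3] (THF, −78 °C) should give the lithium enolate F3. Trapping with N-(5-chloropyridin-2-yl)bis(trifluoromethanesulfonyl)imide gives the tetrasubstituted enol triflate F4. Zinc insertion into 10 (Zn, LiCl, THF) gives the alkylzinc bromide F5. Negishi coupling of this reagent with the triflate under Pd(dppf)Cl2 catalysis gives the C8=C9 olefin F6. Allylic oxidation of the ring methylene C7 (CrO3, 3,5-dimethylpyrazole, CH2Cl2, −20 °C) then gives 13.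

**Further compounds**

F1 | step 5 | (5S,6R)-5-(2-bromopropan-2-yl)-2,6-dimethyl-6-[2-(phenylsulfonyl)prop-2-en-1-yl]cyclohex-2-en-1-one | O=C1C(C)=CC[C@H](C(C)(C)Br)[C@@]1(C)CC(=C)S(=O)(=O)c1ccccc1
F2 | step 4 | (5R,6R)-6-(2-bromoprop-2-en-1-yl)-2,6-dimethyl-5-(prop-1-en-2-yl)cyclohex-2-en-1-one | O=C1C(C)=CC[C@H](C(C)=C)[C@@]1(C)CC(Br)=C
F3 | step 6 | lithium enolate from conjugate reduction of 9 | [Li]OC1=C(C)CC[C@@H]2C(C)(C)CC(S(=O)(=O)c3ccccc3)C[C@@]12C
F4 | step 6 | (4aR,8aR)-2,5,5,8a-tetramethyl-7-(phenylsulfonyl)-3,4,4a,5,6,7,8,8a-octahydronaphthalen-1-yl trifluoromethanesulfonate | O=S(=O)(OC1=C(C)CC[C@@H]2C(C)(C)CC(S(=O)(=O)c3ccccc3)C[C@@]12C)C(F)(F)F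
F5 | step 6 | 4-(trimethylsilyl)but-3-ynylzinc bromide | C[Si](C)(C)C#CCC[Zn]Br
F6 | step 6 | trimethyl{4-[(4aR,8aR)-2,5,5,8a-tetramethyl-7-(phenylsulfonyl)-3,4,4a,5,6,7,8,8a-octahydronaphthalen-1-yl]but-1-yn-1-yl}silane | C[Si](C)(C)C#CCCC1=C(C)CC[C@@H]2C(C)(C)CC(S(=O)(=O)c3ccccc3)C[C@@]12C
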